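# Total synthesis proposal for yanuthone L

## Analysis of the target

1. Yanuthone L (10) is a 7-oxabicyclo[4.1.0]hept-3-en-5-one. Ring A is a cyclohexenone: C1 ketone, C2 vinyl CH, C3 methyl-bearing alkene carbon, C4 acetoxy carbinol, C5 oxirane CH, C6 fully substituted oxirane carbon. Ring B is the oxirane (C5, C6, O). C6 carries an all-E 12′-hydroxyfarnesyl chain (C1′ to C12′).
2. The stereocenters C4, C5 and C6 are contiguous and all R. The acetoxy oxygen O4 and the oxirane oxygen lie on the same face of ring A, and C6 is quaternary and alpha to the ketone.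
3. Ring A is one proton shift away from an arene. A C4 carbinol inside a C2=C3/C5=C6 dienone tautomerizes at once, and in 10 loss of H4 (gamma to the ketone) opens ring B by a vinylogous E1cB path.
4. The chain holds three electron-rich trisubstituted alkenes, which exclude peracids, osmium, halonium and photooxygenation chemistry once it is attached. It cannot be attached late, because an anion or radical next to C6 opens ring B.
5. The hindered secondary O4 is acetylated while the primary allylic O12′ is free, which is the reverse of the natural acylation order.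
6. The difficulty is to set the quaternary C6 and its two neighbours in the absolute sense, on a ring that wants to aromatize, with oxidants that ignore the chain.
7. Two features of the structure are exploited. The cis relation of O4 and the oxygen of ring B is the signature of an epoxidation of C5=C6 directed by a free C4 hydroxyl. The unit C1(=O)–C2=C3(CH3) is the retron of an oxidative 1,3-transposition of a tertiary allylic alcohol at C3.
8. Parking C3 as an sp3 carbinol carbon locks ring A against aromatization long enough for the C4 hydroxyl to direct the epoxidation. The C1 carbonyl is created only afterwards.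

## Retrosynthetic reasoning

**10 to 9.** The C12′–O bond is cut last. With the acetate already on O4, a late allylic hydroxylation of the terminal E-methyl group gives the free primary alcohol without any protecting group. The forward reaction must pick one methyl group out of the chain and leave the electron-poor ring alkene alone.

**9 to 8.** The C1=O bond is cut and a C3–O bond is restored, so the enone becomes the tertiary allylic alcohol 8 with a C1=C2 alkene. This is the cut that defines the route. It removes the only carbonyl of ring A and makes C3 tetrahedral, so no earlier intermediate can tautomerize to an arene. The forward step is a [3,3] oxygen walk from C3 to C1 with oxidation. It also erases the stereocenter at C3, so that centre never has to be controlled.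

**8 to 7.** The acetyl group is moved back from O4 to the neighbouring O3. The acetate of the target is thereby traced to the acetoxy group that dearomatized the ring, and O4 is left free in 7 for the key step.

**7 to 6.** Both C–O bonds of ring B are cut. The precursor 6 is a cyclohexadienol with one controlling stereocenter (C4). The forward reaction must deliver oxygen to C5=C6 only, cis to O4, in the presence of four other alkenes.

**6 to 5.** The C4–H bond is cut, which gives the dienone 5. A catalyst-controlled hydride addition fixes C4 from both enantiomers of 5. The two C3 epimers of 6 converge later, so a racemic dearomatization suffices.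

**5 to 4.** The C3–O bond is cut and ring A becomes the phenol 4, whose oxygen is O4 of the target. The cut is placed at the methyl-bearing ortho carbon, and not at C1 or C4 of the usual para-quinoid manifold, because only this carbon can stay tetrahedral.

**4 to 1 and 2.** The C6–C1′ bond is cut between an aryl anion (3, from 1) and the allylic bromide 2. The para relation of C3 and C6 is bought with 1, and the E alkenes are bought with 2.

## Alternatives that were turned down

**Alternative 1:** This is the textbook cut. Both C–O bonds of ring B are cut at the para-quinoid oxidation level.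
- **Forward key step:** Weitz–Scheffer epoxidation of the monoketal A1 with a hydroperoxide anion and a chiral mediator gives A2. Hydrolysis gives the epoxyquinone A3, then hydride adds at C4 anti to the oxirane, then acetylation.
- **Why turned down:** C4 must be a ketal or a carbonyl while C5=C6 is epoxidized, so no ring stereocenter can steer the event. The absolute sense must come from an external reagent acting on an alpha-branched enone whose two faces differ by nothing nearby.
- The free quinone A4 is worse. Its two alkenes differ only as CH3 versus CH2R, so site selectivity is lost. Its C1′ protons are also acidic under the basic conditions.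
- The sequence is one step shorter on paper, but its weakest point is the stereodefining step. It is kept as a fallback only.

**Alternative 2:** O4 and the oxirane oxygen come from one molecule of dioxygen.
- **Forward key step:** A [4+2] photooxygenation across C3 and C6 of the dienyl silyl ether A5 gives the endoperoxide A6. Metal-induced O–O homolysis gives the cis bis-oxirane, and oxidation at C1 gives A7. Its E1cB opening (H2, C3–O) gives the C2=C3 enone and O4 cis to ring B.
- **Why turned down:** The stereochemical logic is sound, since the addition is suprafacial. However, the oxidant also undergoes ene reactions with three trisubstituted chain alkenes.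
- A5 is an arene hydrate derivative that ionizes easily, and its enantioselective preparation costs more steps than the cascade saves.

**Alternative 3:** C3 and C6 are taken as the carbonyl carbons of p-benzoquinone A8.
- **Forward key steps:** Methyl and farnesyl nucleophiles are added to give the diol A9. Directed epoxidation of C4=C5 gives A10. Payne rearrangement from O6 gives A11, then oxidative transposition of O3 to C1.
- **Why turned down:** The Payne step is an SN2 attack of O6 on C5 from the rear of the old oxirane, so O4 necessarily ends trans to the new ring B and C4 would have to be inverted.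
- The farnesyl metal can also react at its gamma carbon, the diol geometry must be trans, and two hydroxyl groups compete as directing groups. The risk is therefore spread over four steps.

Key step: step 4

Assumption: commercial (2E,6E)-farnesyl bromide is taken as a single geometric isomer, and the ring locants C1 to C6 of 10 are kept for all intermediates.

## Route

Step 1
Reactants: 1 5-bromo-2-methylphenol; 2 (2E,6E)-farnesyl bromide
Product: 4 2-methyl-5-[(2E,6E)-3,7,11-trimethyldodeca-2,6,10-trien-1-yl]phenol, via lithium 5-lithio-2-methylphenolate 3 (not isolated)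
Conditions: n-BuLi (2.1 equiv), THF, −78 °C; CuBr·SMe2 (10 mol %), then 2, −78 to 0 °C; H2O
Reagents that add atoms: none
Why: Bromine–lithium exchange on the preformed lithium phenolate gives the aryl anion 3, and its allylation at the primary carbon of 2, assisted by monovalent copper (aryl-metal allylation, SN2), keeps both E alkenes. Carbon attack should outrun oxygen attack because the aryl anion is by far the stronger nucleophile.

Step 2
Reactants: 4 2-methyl-5-[(2E,6E)-farnesyl]phenol
Product: 5 rac-1-methyl-6-oxo-4-[(2E,6E)-farnesyl]cyclohexa-2,4-dien-1-yl acetate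
Conditions: Pb(OAc)4 (1.1 equiv), CH2Cl2/AcOH, 0 °C
Reagents that add atoms: lead tetraacetate, CC(=O)O[Pb](OC(C)=O)(OC(C)=O)OC(C)=O
Why: Wessely oxidation: the phenol binds to tetravalent lead and an acetate ligand is passed to an ortho carbon. C3 is favoured because its methyl group stabilizes the developing charge, while the other ortho carbon (C5) and the para carbon (C1) are both flanked by the chain-bearing C6. C3 is formed racemic on purpose, since step 6 erases it.

Step 3
Reactants: 5 rac-dienone acetate
Product: 6 (6S)-6-hydroxy-1-methyl-4-[(2E,6E)-farnesyl]cyclohexa-2,4-dien-1-yl acetate (uniform carbinol C4 in target numbering, both C3 epimers)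
Conditions: (R)-2-methyl-CBS-oxazaborolidine (20 mol %), catecholborane (1.5 equiv), toluene, −78 °C; MeOH, pH 7 buffer
Reagents that add atoms: none
Why: Corey–Bakshi–Shibata reduction: the catalyst binds the carbonyl lone pair away from the quaternary flank C3 (large group) and next to the flat vinyl flank C5 (small group), so hydride should reach the same face of C4 in both enantiomers of 5. The two products differ only at the disposable C3, which makes the sequence stereoconvergent. Catecholborane at −78 °C does not hydroborate the chain.

Step 4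
Reactants: 6 (6S)-dienol acetate
Product: 7 (1R,2S,6S)-2-hydroxy-3-methyl-6-[(2E,6E)-farnesyl]-7-oxabicyclo[4.1.0]hept-4-en-3-yl acetate (oxirane oxygen cis to the C4 hydroxyl, both C3 epimers)
Conditions: VO(acac)2 (5 mol %), t-BuOOH (1.2 equiv, decane), 2,6-lutidine (10 mol %), CH2Cl2, −20 to 0 °C
Reagents that add atoms: tert-butyl hydroperoxide, CC(C)(C)OO
Why: VO(acac)2 is oxidized by t-BuOOH to a pentavalent vanadate that binds the C4 alkoxide and a tert-butylperoxo ligand on the same metal, and the activated oxygen is passed inside this complex to the nearest alkene. The closest known reaction type is the hydroxyl-directed vanadium epoxidation of cyclohex-2-enols (cis epoxy alcohols) and of polyenols such as geraniol (only the allylic alkene reacts). Ring B is closed by a concerted suprafacial transfer of one oxygen atom to C5 and C6, a [2+1] addition in which both C–O bonds form on one face. C5 and the quaternary C6 are both controlled by the C4 carbinol of step 3: the metal is tethered to O4, so the oxygen must enter cis to O4, which is the relative configuration of 10, and this holds for either C3 epimer. The step needs site selectivity among five C=C bonds: C5=C6 is the only alkene allylic to the free hydroxyl and is trisubstituted, C1=C2 is only homoallylic, disubstituted and next to the acetoxy-bearing C3, and the chain alkenes cannot reach the bound peroxide. It also needs a ring that stays non-aromatic, which the sp3 carbon C3 secures, helped by the electron-withdrawing O4 that slows ionization of the tertiary acetate and by the lutidine buffer. In one operation the step forms both C–O bonds of ring B and two of the three stereocenters, the quaternary one included, without touching the chain.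

Step 5
Reactants: 7 epoxy alcohol with the acetate on O3
Product: 8 (1R,2S,6S)-3-hydroxy-3-methyl-6-[(2E,6E)-farnesyl]-7-oxabicyclo[4.1.0]hept-4-en-2-yl acetate (both C3 epimers)
Conditions: DBU (20 mol %), toluene, 23 °C
Reagents that add atoms: none
Why: Base-catalysed 1,2-acyl migration through a cyclic orthoacid anion, driven by the change from a crowded tertiary ester to a secondary ester. No stereocenter is touched. The O4 alkoxide cannot start a Payne rearrangement because it is cis to the oxirane.

Step 6
Reactants: 8 tertiary allylic alcohol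
Product: 9 (1R,2R,6R)-3-methyl-5-oxo-6-[(2E,6E)-farnesyl]-7-oxabicyclo[4.1.0]hept-3-en-2-yl acetate
Conditions: [C5H5NH][CrO3Cl] (3 equiv), NaOAc, 4 Å sieves, CH2Cl2, 23 °C
Reagents that add atoms: pyridinium chlorochromate, [O-][Cr](=O)(=O)Cl.c1cc[nH+]cc1
Why: Babler–Dauben oxidative transposition: the chromate ester of hexavalent chromium at O3 undergoes a [3,3] shift to C1 and the secondary chromate collapses to the ketone, as with 1-methylcyclohex-2-enol. C3 becomes sp2, so both epimers of 8 converge on the single compound 9, and C4, C5 and C6 are not involved.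

Step 7
Reactants: 9 12′-deoxy compound
Product: 10 yanuthone L
Conditions: SeO2 (30 mol %), t-BuOOH (2 equiv), salicylic acid (10 mol %), CH2Cl2, 0 °C, stopped at partial conversion
Reagents that add atoms: selenium dioxide, O=[Se]=O (oxygen carrier); tert-butyl hydroperoxide, CC(C)(C)OO (terminal oxygen source)
Why: Riley oxidation (ene reaction, then [2,3] shift) attacks the most accessible and electron-rich alkene, the terminal isopropylidene, and gives the E allylic alcohol, as known for farnesyl derivatives. The ring alkene is electron-poor and the medium contains no base, so the enone, the oxirane and the acetate should persist.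

## Compound list

1 | 5-bromo-2-methylphenol | Cc1ccc(Br)cc1O | starting material
2 | (2E,6E)-farnesyl bromide | BrC/C=C(\C)CC/C=C(\C)CCC=C(C)C | starting material
3 | lithium 5-lithio-2-methylphenolate | Cc1ccc([Li])cc1O[Li] | intermediate
4 | 2-methyl-5-[(2E,6E)-farnesyl]phenol | Cc1ccc(C/C=C(\C)CC/C=C(\C)CCC=C(C)C)cc1O | intermediate
5 | rac-1-methyl-6-oxo-4-[(2E,6E)-farnesyl]cyclohexa-2,4-dien-1-yl acetate | CC(=O)OC1(C)C=CC(C/C=C(\C)CC/C=C(\C)CCC=C(C)C)=CC1=O | intermediate
6 | (6S)-6-hydroxy-1-methyl-4-[(2E,6E)-farnesyl]cyclohexa-2,4-dien-1-yl acetate, both epimers at the acetoxy carbon | O[C@@H]1C(C)(OC(C)=O)C=CC(C/C=C(\C)CC/C=C(\C)CCC=C(C)C)=C1 | intermediate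
7 | (1R,2S,6S)-2-hydroxy-3-methyl-6-[(2E,6E)-farnesyl]-7-oxabicyclo[4.1.0]hept-4-en-3-yl acetate, both C3 epimers | O[C@@H]1C(C)(OC(C)=O)C=C[C@]2(C/C=C(\C)CC/C=C(\C)CCC=C(C)C)O[C@H]12 | intermediate
8 | (1R,2S,6S)-3-hydroxy-3-methyl-6-[(2E,6E)-farnesyl]-7-oxabicyclo[4.1.0]hept-4-en-2-yl acetate, both C3 epimers | CC(=O)O[C@@H]1C(C)(O)C=C[C@]2(C/C=C(\C)CC/C=C(\C)CCC=C(C)C)O[C@H]12 | intermediate
9 | (1R,2R,6R)-3-methyl-5-oxo-6-[(2E,6E)-farnesyl]-7-oxabicyclo[4.1.0]hept-3-en-2-yl acetate | CC(=O)O[C@@H]1C(C)=CC(=O)[C@]2(C/C=C(\C)CC/C=C(\C)CCC=C(C)C)O[C@H]12 | intermediate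
10 | yanuthone L, (1R,2R,6R)-6-[(2E,6E,10E)-12-hydroxy-3,7,11-trimethyldodeca-2,6,10-trien-1-yl]-3-methyl-5-oxo-7-oxabicyclo[4.1.0]hept-3-en-2-yl acetate | CC(=O)O[C@@H]1C(C)=CC(=O)[C@]2(C/C=C(\C)CC/C=C(\C)CC/C=C(\C)CO)O[C@H]12 | target

## Step count and least certain steps

Total step count: 7. Longest linear sequence: 7 (from 1 or 2).

**Step 4 (key step).**
- **What may go wrong:** The Lewis-acidic vanadium may ionize the tertiary allylic acetate, followed by loss of H4 and rearomatization. The carbinol may be oxidized back to the dienone. Oxygen may leak to the homoallylic C1=C2 alkene.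
- **Fallback (sets out from 2, comes back at 9):** Ring B is made by nucleophilic instead of directed epoxidation. The sodium salt of m-cresol is C-alkylated with 2 in toluene, at the free ortho carbon para to the methyl group, to give 2-[(2E,6E)-farnesyl]-5-methylphenol F1. PhI(OAc)2 (2.2 equiv) in MeOH oxidizes it to the para-quinone monoketal F2, in which only the C5=C6 enone has an unsubstituted beta carbon. Weitz–Scheffer epoxidation with trityl hydroperoxide, NaHMDS and the diisopropyl tartrate antipode that serves the (5R,6R) series gives the epoxy ketal F3. Mild aqueous acid frees the epoxyquinone F4. LiBH(s-Bu)3 at −78 °C attacks the C4 carbonyl from the face opposite to the oxirane oxygen, because the C1 carbonyl is screened on that face by C1′. Quenching the alkoxide with Ac2O gives 9.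

**Step 2.**
- **What may go wrong:** Acetoxylation may occur at the unsubstituted ortho or para carbon, with further oxidation of those products, because only one of the three activated positions is blocked.
- **Fallback (sets out from 2, comes back at 8):** The site of dearomatization is fixed by a methoxy group and the methyl group is brought in later as a nucleophile. 5-Bromo-2-methoxyphenol is metalated and allylated with 2 as in step 1 to give 5-[(2E,6E)-farnesyl]-2-methoxyphenol F5. PhI(OAc)2 in MeOH gives the achiral ortho-quinone monoketal F6. The reduction of step 3 gives the dienol F7, and the epoxidation of step 4 gives the epoxy alcohol F8. Oxalic acid on wet silica unmasks the hydroxy enone F9. MeMgBr with CeCl3 adds to the C3 carbonyl to give the diol F10. Ac2O in pyridine acetylates only the secondary O4 and gives 8.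

**Step 3.**
- **What may go wrong:** Facial selectivity may be poor for the enantiomer of 5 whose own bias (hydride anti to the acetoxy group) opposes the catalyst. Acyl migration or loss of the acetoxy group may occur during work-up.
- **Fallback (sets out from 5, comes back at 6 as its single cis epimer):** Substrate control is followed by resolution. Luche reduction (NaBH4, CeCl3·7H2O, MeOH, −78 °C) delivers hydride anti to the acetoxy group and gives the racemic cis dienol F11. A lipase with vinyl acetate acylates the (6R) antipode by the usual size rule to the diacetate F12, which is separated, and the remaining (6S) alcohol goes on.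

**Step 6.**
- **What may go wrong:** The acidic chromium reagent may open the vinyl oxirane. The neighbouring acetate may participate at an ionized C3. The shift to C1, which sits next to the quaternary C6, may be slow.
- **Fallback (sets out from 8, comes back at 9):** Transposition and oxidation are separated. Ph3SiOReO3 (catalytic, heptavalent rhenium, Et2O, −50 to 0 °C) isomerizes 8 without change of oxidation level to the secondary allylic alcohol F13. Dess–Martin periodinane with NaHCO3 then gives 9.

**Step 7.**
- **What may go wrong:** Over-oxidation to the enal, attack at internal allylic positions, and slow acid-induced opening of ring B during the long reaction time needed for conversion.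
- **Fallback (sets out from 1, comes back at 10):** The oxygen is brought in with the chain. Riley oxidation of commercial (2E,6E)-farnesyl acetate gives the 12-hydroxy acetate F14. TBSCl with imidazole gives the silyl ether F15, K2CO3 in MeOH gives the allylic alcohol F16, and CBr4 with PPh3 gives the bromide F17. F17 replaces 2 in step 1 and gives the silyloxy phenol F18. Steps 2 to 6 then give in turn the dienone acetate F19, the dienol F20, the epoxy alcohol F21, the tertiary alcohol F22 and the silyl ether of 10 F23. HF·pyridine removes the silyl group and gives 10.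

## Further compounds

F1 | step 4 | 2-[(2E,6E)-farnesyl]-5-methylphenol | Cc1ccc(C/C=C(\C)CC/C=C(\C)CCC=C(C)C)c(O)c1
F2 | step 4 | 2-[(2E,6E)-farnesyl]-4,4-dimethoxy-5-methylcyclohexa-2,5-dien-1-one | COC1(OC)C=C(C/C=C(\C)CC/C=C(\C)CCC=C(C)C)C(=O)C=C1C
F3 | step 4 | (5S,6R)-5,6-epoxy-6-[(2E,6E)-farnesyl]-4,4-dimethoxy-3-methylcyclohex-2-en-1-one | COC1(OC)C(C)=CC(=O)[C@]2(C/C=C(\C)CC/C=C(\C)CCC=C(C)C)O[C@H]12
F4 | step 4 | (5S,6R)-5,6-epoxy-6-[(2E,6E)-farnesyl]-3-methylcyclohex-2-ene-1,4-dione | O=C1C(C)=CC(=O)[C@]2(C/C=C(\C)CC/C=C(\C)CCC=C(C)C)O[C@H]12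
F5 | step 2 | 5-[(2E,6E)-farnesyl]-2-methoxyphenol | COc1ccc(C/C=C(\C)CC/C=C(\C)CCC=C(C)C)cc1O
F6 | step 2 | 3-[(2E,6E)-farnesyl]-6,6-dimethoxycyclohexa-2,4-dien-1-one | COC1(OC)C=CC(C/C=C(\C)CC/C=C(\C)CCC=C(C)C)=CC1=O
F7 | step 2 | (1S)-3-[(2E,6E)-farnesyl]-6,6-dimethoxycyclohexa-2,4-dien-1-ol | O[C@@H]1C(OC)(OC)C=CC(C/C=C(\C)CC/C=C(\C)CCC=C(C)C)=C1
F8 | step 2 | 6-[(2E,6E)-farnesyl]-3,3-dimethoxy-7-oxabicyclo[4.1.0]hept-4-en-2-ol, oxirane cis to the hydroxyl | O[C@@H]1C(OC)(OC)C=C[C@]2(C/C=C(\C)CC/C=C(\C)CCC=C(C)C)O[C@H]12
F9 | step 2 | 6-[(2E,6E)-farnesyl]-2-hydroxy-7-oxabicyclo[4.1.0]hept-4-en-3-one, oxirane cis to the hydroxyl | O[C@@H]1C(=O)C=C[C@]2(C/C=C(\C)CC/C=C(\C)CCC=C(C)C)O[C@H]12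
F10 | step 2 | 6-[(2E,6E)-farnesyl]-3-methyl-7-oxabicyclo[4.1.0]hept-4-ene-2,3-diol, oxirane cis to the secondary hydroxyl | O[C@@H]1C(C)(O)C=C[C@]2(C/C=C(\C)CC/C=C(\C)CCC=C(C)C)O[C@H]12
F11 | step 3 | rac-(1R*,6S*)-6-hydroxy-1-methyl-4-[(2E,6E)-farnesyl]cyclohexa-2,4-dien-1-yl acetate (the enantiomer that goes on is drawn) | O[C@@H]1[C@](C)(OC(C)=O)C=CC(C/C=C(\C)CC/C=C(\C)CCC=C(C)C)=C1
F12 | step 3 | (1S,6R)-1-methyl-4-[(2E,6E)-farnesyl]cyclohexa-2,4-diene-1,6-diyl diacetate | CC(=O)O[C@H]1[C@@](C)(OC(C)=O)C=CC(C/C=C(\C)CC/C=C(\C)CCC=C(C)C)=C1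
F13 | step 6 | 6-[(2E,6E)-farnesyl]-5-hydroxy-3-methyl-7-oxabicyclo[4.1.0]hept-3-en-2-yl acetate | CC(=O)O[C@@H]1C(C)=CC(O)[C@]2(C/C=C(\C)CC/C=C(\C)CCC=C(C)C)O[C@H]12
F14 | step 7 | (2E,6E,10E)-12-hydroxyfarnesyl acetate | CC(=O)OC/C=C(\C)CC/C=C(\C)CC/C=C(\C)CO
F15 | step 7 | (2E,6E,10E)-12-(tert-butyldimethylsilyloxy)farnesyl acetate | CC(=O)OC/C=C(\C)CC/C=C(\C)CC/C=C(\C)CO[Si](C)(C)C(C)(C)C
F16 | step 7 | (2E,6E,10E)-12-(tert-butyldimethylsilyloxy)farnesol | OC/C=C(\C)CC/C=C(\C)CC/C=C(\C)CO[Si](C)(C)C(C)(C)C
F17 | step 7 | (2E,6E,10E)-12-(tert-butyldimethylsilyloxy)farnesyl bromide | BrC/C=C(\C)CC/C=C(\C)CC/C=C(\C)CO[Si](C)(C)C(C)(C)C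
F18 | step 7 | 12′-silyloxy analogue of 4 | Cc1ccc(C/C=C(\C)CC/C=C(\C)CC/C=C(\C)CO[Si](C)(C)C(C)(C)C)cc1O
F19 | step 7 | 12′-silyloxy analogue of 5 (racemic) | CC(=O)OC1(C)C=CC(C/C=C(\C)CC/C=C(\C)CC/C=C(\C)CO[Si](C)(C)C(C)(C)C)=CC1=O
F20 | step 7 | 12′-silyloxy analogue of 6 | O[C@@H]1C(C)(OC(C)=O)C=CC(C/C=C(\C)CC/C=C(\C)CC/C=C(\C)CO[Si](C)(C)C(C)(C)C)=C1
F21 | step 7 | 12′-silyloxy analogue of 7 | O[C@@H]1C(C)(OC(C)=O)C=C[C@]2(C/C=C(\C)CC/C=C(\C)CC/C=C(\C)CO[Si](C)(C)C(C)(C)C)O[C@H]12
F22 | step 7 | 12′-silyloxy analogue of 8 | CC(=O)O[C@@H]1C(C)(O)C=C[C@]2(C/C=C(\C)CC/C=C(\C)CC/C=C(\C)CO[Si](C)(C)C(C)(C)C)O[C@H]12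
F23 | step 7 | tert-butyldimethylsilyl ether of 10 | CC(=O)O[C@@H]1C(C)=CC(=O)[C@]2(C/C=C(\C)CC/C=C(\C)CC/C=C(\C)CO[Si](C)(C)C(C)(C)C)O[C@H]12
A1 | alternative 1 | 2-[(2E,6E)-farnesyl]-4,4-dimethoxy-5-methylcyclohexa-2,5-dien-1-one | COC1(OC)C=C(C/C=C(\C)CC/C=C(\C)CCC=C(C)C)C(=O)C=C1C
A2 | alternative 1 | (5S,6R)-5,6-epoxy-6-[(2E,6E)-farnesyl]-4,4-dimethoxy-3-methylcyclohex-2-en-1-one | COC1(OC)C(C)=CC(=O)[C@]2(C/C=C(\C)CC/C=C(\C)CCC=C(C)C)O[C@H]12
A3 | alternative 1 | (5S,6R)-5,6-epoxy-6-[(2E,6E)-farnesyl]-3-methylcyclohex-2-ene-1,4-dione | O=C1C(C)=CC(=O)[C@]2(C/C=C(\C)CC/C=C(\C)CCC=C(C)C)O[C@H]12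
A4 | alternative 1 | 2-[(2E,6E)-farnesyl]-5-methyl-1,4-benzoquinone | CC1=CC(=O)C(C/C=C(\C)CC/C=C(\C)CCC=C(C)C)=CC1=O
A5 | alternative 2 | tert-butyldimethylsilyl ether of 2-[(2E,6E)-farnesyl]-5-methylcyclohexa-2,4-dien-1-ol | CC(C)(C)[Si](C)(C)O[C@@H]1CC(C)=CC=C1C/C=C(\C)CC/C=C(\C)CCC=C(C)C
A6 | alternative 2 | 1-[(2E,6E)-farnesyl]-4-methyl-7-(tert-butyldimethylsilyloxy)-2,3-dioxabicyclo[2.2.2]oct-5-ene, peroxide bridge anti to the silyloxy group | C[C@@]12C[C@@H](O[Si](C)(C)C(C)(C)C)[C@@](C/C=C(\C)CC/C=C(\C)CCC=C(C)C)(C=C1)OO2
A7 | alternative 2 | cis-2,3:4,5-diepoxy-2-[(2E,6E)-farnesyl]-5-methylcyclohexan-1-one | C[C@@]12CC(=O)[C@]3(C/C=C(\C)CC/C=C(\C)CCC=C(C)C)O[C@@H]3[C@@H]1O2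
A8 | alternative 3 | p-benzoquinone | O=C1C=CC(=O)C=C1
A9 | alternative 3 | trans-1-[(2E,6E)-farnesyl]-4-methylcyclohexa-2,5-diene-1,4-diol | C[C@]1(O)C=C[C@@](O)(C/C=C(\C)CC/C=C(\C)CCC=C(C)C)C=C1
A10 | alternative 3 | 5,6-epoxy-1-[(2E,6E)-farnesyl]-4-methylcyclohex-2-ene-1,4-diol, oxirane cis to the methyl carbinol oxygen | C[C@]1(O)C=C[C@@](O)(C/C=C(\C)CC/C=C(\C)CCC=C(C)C)[C@H]2O[C@@H]12
A11 | alternative 3 | Payne isomer, 6-[(2E,6E)-farnesyl]-3-methyl-7-oxabicyclo[4.1.0]hept-4-ene-2,3-diol with the secondary hydroxyl trans to the oxirane | C[C@]1(O)C=C[C@]2(C/C=C(\C)CC/C=C(\C)CCC=C(C)C)O[C@@H]2[C@H]1O
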